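**Retrosynthetic overview**
- Last ring formed: ring C of flavone unit 2, by one-pot BCl3 dealkylation and acid cyclodehydration of an aryl 2,4,6-trimethoxyphenyl 1,3-diketone; that ring A is symmetric, so only one mode of closure exists.
- Key C–C disconnection: C2–C3 of unit 2, between the aldehyde carbon of an 8-(4-formylphenoxy)flavone (used as a carbene-bound acyl anion equivalent) and the CH2Cl carbon of 2-chloro-1-(2,4,6-trimethoxyphenyl)ethanone.
- Diaryl ether: SNAr of the C8 phenol of a 5,8-dihydroxyflavone on 4-fluorobenzaldehyde; the C8 oxygen comes from an Elbs oxidation para to the chelated 5-OH, which fixes the 8-linkage because the ring oxygen is already in ring C.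
- Flavone unit 1 (rings A, C and B) is taken intact from the bulk commercial flavone apigenin after 7-O-benzylation and 4'-O-methylation; the chloro ketone comes from 1,3,5-trimethoxybenzene and chloroacetyl chloride.
- Ring order: unit 1 (purchased core) → ring B of unit 2 (ether) → ring A of unit 2 (key bond) → ring C of unit 2 (last).

Assumption: the target has no stereocentre and no configurationally stable axis, so "single enantiomer" is read as the one achiral compound drawn; no stereocontrol is needed.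

**Route**

Step 1
Reactants: 1 apigenin
Product: 3 7-(benzyloxy)-5-hydroxy-2-(4-methoxyphenyl)-4H-chromen-4-one, via 7-O-benzylapigenin 2 (not isolated)
Conditions: BnBr (1.05 equiv), K2CO3 (2.5 equiv), DMF, 0 → 25 °C, 8 h; then MeI (1.5 equiv), 25 °C, 6 h
Reagents that add atoms: benzyl bromide BrCc1ccccc1; iodomethane CI
Why: Two Williamson etherifications in order of acidity: the 7-OH (vinylogous acid para to the C4 carbonyl) is benzylated first, the 4'-OH is then methylated, and the 5-OH stays free because its hydrogen bond to C4=O keeps it from being alkylated by K2CO3 at 25 °C.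

Step 2
Reactants: 3 7-(benzyloxy)-5-hydroxy-2-(4-methoxyphenyl)-4H-chromen-4-one
Product: 5 7-(benzyloxy)-5,8-dihydroxy-2-(4-methoxyphenyl)-4H-chromen-4-one, via potassium 8-sulfate ester 4 (not isolated)
Conditions: K2S2O8 (1.5 equiv), 10% aq. KOH, pyridine, 15–20 °C, 24 h; then 2 M HCl, 90 °C, 1 h, N2
Reagents that add atoms: potassium peroxodisulfate [K+].[K+].[O-]S(=O)(=O)OOS(=O)(=O)[O-]
Why: Elbs persulfate oxidation, in which the 5-phenoxide attacks the peroxide bond through its para carbon C8 (C6 is ortho and is not attacked) and acid hydrolysis of the aryl sulfate leaves the new hydroxyl at C8, next to a ring oxygen that is already locked in ring C.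

Step 3
Reactants: 5 7-(benzyloxy)-5,8-dihydroxy-2-(4-methoxyphenyl)-4H-chromen-4-one; 6 4-fluorobenzaldehyde
Product: 7 4-{[7-(benzyloxy)-5-hydroxy-2-(4-methoxyphenyl)-4-oxo-4H-chromen-8-yl]oxy}benzaldehyde
Conditions: K2CO3 (1.5 equiv), 6 (1.3 equiv), degassed DMF, 100 °C, 12 h, Ar
Reagents that add atoms: none
Why: Nucleophilic aromatic substitution (SNAr) in which the free, more acidic C8 phenoxide displaces fluoride para to the formyl group while the chelated 5-OH is a far poorer nucleophile, air being excluded so that the hydroquinone is not oxidised.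

Step 4
Reactants: 8 1,3,5-trimethoxybenzene; 9 chloroacetyl chloride
Product: 10 2-chloro-1-(2,4,6-trimethoxyphenyl)ethan-1-one
Conditions: AlCl3 (1.1 equiv), CH2Cl2, −10 → 0 °C, 1 h
Reagents that add atoms: none
Why: Friedel–Crafts acylation of a threefold-activated symmetric arene whose three free positions are equivalent, run cold and short so that AlCl3 does not cleave an ortho methoxy group.

Step 5
Reactants: 7 4-{[7-(benzyloxy)-5-hydroxy-2-(4-methoxyphenyl)-4-oxo-4H-chromen-8-yl]oxy}benzaldehyde; 10 2-chloro-1-(2,4,6-trimethoxyphenyl)ethan-1-one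
Product: 11 1-(4-{[7-(benzyloxy)-5-hydroxy-2-(4-methoxyphenyl)-4-oxo-4H-chromen-8-yl]oxy}phenyl)-3-(2,4,6-trimethoxyphenyl)propane-1,3-dione
Conditions: 3-benzyl-5-(2-hydroxyethyl)-4-methylthiazolium chloride (30 mol %), i-Pr2NEt (1.3 equiv), DMF, 60 °C, 10 (1.2 equiv) added over 6 h, N2
Reagents that add atoms: none
Why: Proposed new method: the thiazol-2-ylidene adds to the unhindered, non-enolisable aldehyde of 7 to give the enaminol (acyl anion equivalent), whose former carbonyl carbon displaces chloride from the CH2Cl group of 10 (α-halo ketones are exceptionally SN2-active and the two ortho methoxy groups shield the ketone of 10 from cross-benzoin attack), after which the adduct collapses to the 1,3-diketone and releases the carbene, the reversible benzoin self-coupling of 7 acting only as a reservoir and the weak amine base leaving the chelated 5-OH protonated; the closest known reaction types are the carbene-catalysed intramolecular acylation of alkyl halides or sulfonates to chroman-4-ones and the Stetter reaction, and no stereocentre is formed.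

Step 6
Reactants: 11 1-(4-{[7-(benzyloxy)-5-hydroxy-2-(4-methoxyphenyl)-4-oxo-4H-chromen-8-yl]oxy}phenyl)-3-(2,4,6-trimethoxyphenyl)propane-1,3-dione
Product: 13 5,7-dihydroxy-8-[4-(5-hydroxy-7-methoxy-4-oxo-4H-chromen-2-yl)phenoxy]-2-(4-methoxyphenyl)-4H-chromen-4-one, via tetraphenolic diketone 12 (not isolated)
Conditions: BCl3 (10 equiv), C6HMe5 (3 equiv), CH2Cl2, −78 → 25 °C, 16 h; then MeOH, conc. HCl (cat.), 65 °C, 2 h
Reagents that add atoms: none
Why: BCl3 removes the benzyl group (cation trapped by pentamethylbenzene) and, by chelation to the aryl ketone, only the two ortho methoxy groups, leaving both para methoxy groups, and the freed 2,6-dihydroxyaryl 1,3-diketone then undergoes the acid-catalysed cyclodehydration that ends a Baker–Venkataraman flavone synthesis, the symmetric ring A allowing only one product.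

**Compound list**

1 | apigenin, 5,7-dihydroxy-2-(4-hydroxyphenyl)-4H-chromen-4-one | O=c1cc(-c2ccc(O)cc2)oc2cc(O)cc(O)c12 | starting material
2 | 7-O-benzylapigenin, 7-(benzyloxy)-5-hydroxy-2-(4-hydroxyphenyl)-4H-chromen-4-one (formed in situ) | O=c1cc(-c2ccc(O)cc2)oc2cc(OCc3ccccc3)cc(O)c12 | intermediate
3 | 7-(benzyloxy)-5-hydroxy-2-(4-methoxyphenyl)-4H-chromen-4-one | COc1ccc(cc1)-c1cc(=O)c2c(O)cc(OCc3ccccc3)cc2o1 | intermediate
4 | potassium 7-(benzyloxy)-5-hydroxy-2-(4-methoxyphenyl)-4-oxo-4H-chromen-8-yl sulfate (formed in situ) | COc1ccc(cc1)-c1cc(=O)c2c(O)cc(OCc3ccccc3)c(OS(=O)(=O)[O-])c2o1.[K+] | intermediate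
5 | 7-(benzyloxy)-5,8-dihydroxy-2-(4-methoxyphenyl)-4H-chromen-4-one | COc1ccc(cc1)-c1cc(=O)c2c(O)cc(OCc3ccccc3)c(O)c2o1 | intermediate
6 | 4-fluorobenzaldehyde | O=Cc1ccc(F)cc1 | starting material
7 | 4-{[7-(benzyloxy)-5-hydroxy-2-(4-methoxyphenyl)-4-oxo-4H-chromen-8-yl]oxy}benzaldehyde | COc1ccc(cc1)-c1cc(=O)c2c(O)cc(OCc3ccccc3)c(Oc3ccc(C=O)cc3)c2o1 | intermediate
8 | 1,3,5-trimethoxybenzene | COc1cc(OC)cc(OC)c1 | starting material
9 | chloroacetyl chloride | ClCC(Cl)=O | starting material
10 | 2-chloro-1-(2,4,6-trimethoxyphenyl)ethan-1-one | COc1cc(OC)c(C(=O)CCl)c(OC)c1 | intermediate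
11 | 1-(4-{[7-(benzyloxy)-5-hydroxy-2-(4-methoxyphenyl)-4-oxo-4H-chromen-8-yl]oxy}phenyl)-3-(2,4,6-trimethoxyphenyl)propane-1,3-dione (drawn as the diketo form) | COc1ccc(cc1)-c1cc(=O)c2c(O)cc(OCc3ccccc3)c(Oc3ccc(cc3)C(=O)CC(=O)c3c(OC)cc(OC)cc3OC)c2o1 | intermediate
12 | 1-(2,6-dihydroxy-4-methoxyphenyl)-3-(4-{[5,7-dihydroxy-2-(4-methoxyphenyl)-4-oxo-4H-chromen-8-yl]oxy}phenyl)propane-1,3-dione (formed in situ) | COc1ccc(cc1)-c1cc(=O)c2c(O)cc(O)c(Oc3ccc(cc3)C(=O)CC(=O)c3c(O)cc(OC)cc3O)c2o1 | intermediate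
13 | 5,7-dihydroxy-8-[4-(5-hydroxy-7-methoxy-4-oxo-4H-chromen-2-yl)phenoxy]-2-(4-methoxyphenyl)-4H-chromen-4-one (CNP0124888.0, achiral) | COc1ccc(cc1)-c1cc(=O)c2c(O)cc(O)c(Oc3ccc(cc3)-c3cc(=O)c4c(O)cc(OC)cc4o3)c2o1 | target

**Step count and risks**

Total steps: 6. Longest linear sequence: 5 steps (steps 1, 2, 3, 5, 6 from apigenin); step 4 is a one-step side branch.

The least secure operation is step 5. The carbene can be consumed by alkylation with 10, and the diketone enolate can be alkylated a second time. The fallback reverses the roles of the two partners and sets out from 7 and 10. Reduction of 10 with CrCl2 (2.5 equiv) and LiI (0.2 equiv) in THF at 25 °C gives its chromium enolate, which adds to the aldehyde of 7 in a Reformatsky-type aldol. The product is racemic 3-(4-{[7-(benzyloxy)-5-hydroxy-2-(4-methoxyphenyl)-4-oxo-4H-chromen-8-yl]oxy}phenyl)-3-hydroxy-1-(2,4,6-trimethoxyphenyl)propan-1-one F1. Oxidation of this secondary alcohol with 1,1,1-triacetoxy-1,1-dihydro-1,2-benziodoxol-3(1H)-one in CH2Cl2 at 25 °C removes the stereocentre and comes back to the route at 11.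

Second is step 2. Elbs oxidations of chelated 5-hydroxyflavones commonly stop at 20–40 % conversion with recovered 3. The fallback sets out from 3 and oxidises it with PhI(OCOCF3)2 (2.2 equiv) in MeCN/H2O at 0 °C to the para-quinone 7-(benzyloxy)-2-(4-methoxyphenyl)-4H-chromene-4,5,8-trione F2. Reduction of F2 with Na2S2O4 in EtOAc/H2O at 25 °C comes back to the route at 5.

Third is step 6. The second ortho methoxy group may resist BCl3 while the diketone is held as a boron chelate. The fallback sets out from 11 and changes the order of events. BCl3 (3.5 equiv) with C6HMe5 in CH2Cl2 at −78 → 0 °C cleaves only the benzyl ether and one ortho methoxy group, giving 1-(4-{[5,7-dihydroxy-2-(4-methoxyphenyl)-4-oxo-4H-chromen-8-yl]oxy}phenyl)-3-(2-hydroxy-4,6-dimethoxyphenyl)propane-1,3-dione F3. Ring closure with catalytic H2SO4 in AcOH at 100 °C gives the isolable 8-[4-(5,7-dimethoxy-4-oxo-4H-chromen-2-yl)phenoxy]-5,7-dihydroxy-2-(4-methoxyphenyl)-4H-chromen-4-one F4. The remaining methoxy group, now peri to the C4 carbonyl of a finished flavone, is then cleaved with AlCl3 in MeCN at 60 °C, which arrives at 13.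

**Further compounds**

F1 | step 5 | racemic 3-(4-{[7-(benzyloxy)-5-hydroxy-2-(4-methoxyphenyl)-4-oxo-4H-chromen-8-yl]oxy}phenyl)-3-hydroxy-1-(2,4,6-trimethoxyphenyl)propan-1-one | COc1ccc(cc1)-c1cc(=O)c2c(O)cc(OCc3ccccc3)c(Oc3ccc(cc3)C(O)CC(=O)c3c(OC)cc(OC)cc3OC)c2o1
F2 | step 2 | 7-(benzyloxy)-2-(4-methoxyphenyl)-4H-chromene-4,5,8-trione | COc1ccc(cc1)C1=CC(=O)C2=C(O1)C(=O)C(OCc1ccccc1)=CC2=O
F3 | step 6 | 1-(4-{[5,7-dihydroxy-2-(4-methoxyphenyl)-4-oxo-4H-chromen-8-yl]oxy}phenyl)-3-(2-hydroxy-4,6-dimethoxyphenyl)propane-1,3-dione | COc1ccc(cc1)-c1cc(=O)c2c(O)cc(O)c(Oc3ccc(cc3)C(=O)CC(=O)c3c(O)cc(OC)cc3OC)c2o1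
F4 | step 6 | 8-[4-(5,7-dimethoxy-4-oxo-4H-chromen-2-yl)phenoxy]-5,7-dihydroxy-2-(4-methoxyphenyl)-4H-chromen-4-one | COc1ccc(cc1)-c1cc(=O)c2c(O)cc(O)c(Oc3ccc(cc3)-c3cc(=O)c4c(OC)cc(OC)cc4o3)c2o1
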